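**Assumption (remark on the chemistry):** atom labels C1–C7a follow the target numbering throughout; the carbons that end as C1 and C7 (each α to an ester or lactone carbonyl) are carried as epimer mixtures from 7 to 32, because C7 becomes trigonal in step 13 and C1 is equilibrated in step 15.

## Structural features

The target is a trans-fused bicyclo[4.3.0]nonene: cyclopentanone ring A (C1, C2, C3, C3a, C7a) shares the C3a–C7a bond with cyclohexene ring B (C3a, C4=C5, C6, C7, C7a). Six stereocentres are contiguous: C1 (ethyl) and C3 (methyl) flank the ketone, C3a and C7a form the ring fusion, and C6 (ethyl, (E)-styryl) and C7 (ethyl, CO2H) are adjacent quaternary carbons. The C6 ethyl, the C7 ethyl and the C7a–C1 bond lie on one face of ring B. C1 and C3 are epimerisable, and in the target each substituent is trans to its neighbour at the ring fusion, which is the thermodynamic arrangement; C3a, C7a, C6 and C7 cannot be corrected later. The fragile groups are the styrene and the trisubstituted C4=C5 alkene (the C7 acid can lactonise onto either under strong acid) and the hindered tertiary acid. The real difficulty is the C6–C7 bond between two fully substituted carbons and its relation to the trans ring fusion. The array HO2C–C7–C6–C5=C4 in ring B is a γ,δ-unsaturated acid, so C6–C7 can be made by a [3,3] shift of a δ-lactone ketene acetal whose ring oxygen sits on C4 and whose C4 carries the dienyl group; ring B then arises by contraction of that lactone.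

## Logic of the disconnections

**34 ⇒ 32.** A methoxycarbonyl group is added back at C3 and the C1/C3 configurations are left open. This exposes a β-keto ester, the retron of a ring-A acylation, and removes two stereocentres from the problem. The forward step needs a neutral dealkoxycarbonylation that spares the alkenes and the acid, and a final base equilibration that must give the trans,trans ketone.

**32 ⇒ 30.** The C2–C3 bond and the C3–CH3 bond are cut. Ring A becomes two ester arms on a trans-1,2-disubstituted cyclohexene. The forward step needs the enolate of the unbranched C3 ester to attack the C1 ester while the C7 carboxylate stays inert, and it must close a trans-fused five-membered ring.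

**30 ⇒ 27 (key).** C6–C7 is cut and C4–O is re-formed. Both quaternary carbons and ring B collapse to a δ-lactone with one quaternary carbinol carbon (C4) and an (E,E)-dienyl group. The forward step needs a ketene acetal at the lactone only, a boat transition state, the (E)-C5=C6 geometry, and the correct C4, C3a and C7a configurations. Ring A must stay open, since a trans-fused five-membered ring cannot span the boat.

**27 ⇒ 24.** The lactone acyl bond O–C8 is cut and the C4 oxygen is re-attached to the C3-arm carboxyl, giving a γ-lactone. A tertiary C4 alkoxide next to an unbranched γ-ester closes the five-membered lactone first, so that lactone is accepted as the resting form and exchanged afterwards. The forward step must mask the C3 carboxyl as its salt while the six-membered lactone closes, and the choice between the two identical butanoate arms sets C7a.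

**24 ⇒ 22.** The C4–CH3 bond is cut. The C3a stereocentre, with its branched C7a chain as the large group, should steer methyl to the required C4 face (Felkin–Anh). The opposite order, dienyl addition to a methyl ketone, would deliver the C4 epimer under the same model. The forward step needs clean 1,2-addition without enolisation.

**22 ⇒ 13 + 19.** The C4–C5 bond is cut into an acyl donor and a dienyl metal. The coupling must be neutral so that C3a and the diene geometry survive.

**13 ⇒ 10 (+ 8).** The C3a–C3 bond is cut and the thioester is traced back to an acyl oxazolidinone. An auxiliary-controlled alkylation sets C3a, the centre from which C4 is then induced, in absolute terms.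

**10 ⇒ 7 ⇒ 5 ⇒ 3 ⇒ 1 + 2.** The N-acyl bond, the two C–ethyl bonds, one carboxyl group and the C3a–C7a bond are cut in turn. This reaches a malonate and a glutaconate. A soft malonate donor avoids the acid–base problem that a simple ketone or ester enolate would have with the acidic glutaconate.

**19 ⇒ 17 ⇒ 15 ⇒ 14.** The C6–ethyl and C5–I bonds are cut (syn carbometalation of an enyne), and the alkyne is traced to an aldehyde. The forward carbometalation must place ethyl on the internal carbon and keep the styryl alkene intact.

## Other disconnections considered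

**Alternative 1:** The cut is through C7–C7a and C3a–C4. The forward key step is a [4+2] cycloaddition of the pyranone A1 with the fumarate A2 to the bridged lactone A3, which keeps the CO2 bridge as the future C7 carboxyl.
- In its favour: it is convergent and makes ring B, the C7 quaternary carbon with its carboxyl carbon and the trans C3a/C7a relationship (from the (E)-diester, stereospecifically) in one step. On these points it is better than the chosen plan, which needs a selection between two arms for C7a.
- Against it here: C6 is still trigonal in A3. The second quaternary carbon would have to be made afterwards by intermolecular delivery of a styryl group to a hindered, ethyl-bearing alkene terminus with opening of the bridge. Bridged pyranone adducts also tend to lose CO2 on heating, and the two ester carbons on C3a and C7a would need a one-carbon insertion plus ethyl and methyl groups to become ring A.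
- Comparison: both plans deliver the C7 carboxyl directly (equal). A3 is reached in fewer steps (better). The chosen plan forms both quaternary carbons intramolecularly in one event, which A3 does not (worse for Alternative 1).

**Alternative 2:** The cut is through C3a–C7a, C1–C2 and C2–C3. The forward key step is a cyclocarbonylation of the acyclic dienyne A4 ([RhCl(CO)2]2 or Co2(CO)8, CO) to the bicyclic enone A5.
- In its favour: both rings close in one catalytic step, ring A needs no extra carbon that must be excised later, and the C3 configuration follows from alkene geometry. In ring and step economy it is better than the chosen plan.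
- Against it here: A4 already contains the vicinal quaternary pair C6/C7, which would have to be built in an open chain with no ring to help. The six-membered ring closure is the slower mode for this reaction type. The tetrasubstituted enone in A5 must then be reduced with control of C7a (trans fusion) and C1, and the C6 vinyl group exchanged for styryl.
- Comparison: equal at C1/C3 (thermodynamic in both); better for ring A; worse for C6/C7 and for ring-fusion control, which the chosen plan derives from one lactone.

**Alternative 3:** The cut is through C4=C5. The forward key step is ring-closing metathesis of the triene A6 (second-generation Grubbs catalyst), in which one of two diastereotopic vinyl groups on C6 joins the C3a isopropenyl group to give A7.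
- In its favour: the conditions are neutral and catalytic, ring A and the trans fusion are in place beforehand, and no acid-labile tertiary dienylic ester is carried. On functional-group tolerance it is better than the chosen plan.
- Against it here: A6 still needs the C6–C7 bond between two fully substituted carbons, made without pericyclic help. Closing a trisubstituted alkene from a 1,1-disubstituted alkene next to a quaternary carbon is slow, and the remaining vinyl must still become styryl.
- Comparison: both plans rely on substrate conformation for C6 (equal); Alternative 3 is milder (better); it does not solve the vicinal quaternary bond and adds steps (worse).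

Key step: step 13

## Route

Step 1
Reactants: 1 di-tert-butyl propanedioate; 2 dimethyl (2E)-pent-2-enedioate
Product: 3 1,1-di-tert-butyl 3-methyl 2-(2-methoxy-2-oxoethyl)propane-1,1,3-tricarboxylate
Conditions: KOtBu (10 mol %), THF, 0 → 25 °C
Reagents that add atoms: none
Why: Base-catalysed Michael addition of the malonate anion to the β-carbon of the glutaconate makes the C3a–C7a bond and puts two acetate arms on C7a; no stereocentre is formed. The doubly stabilised donor is regenerated by proton transfer, so catalytic base suffices and the acidic γ-hydrogens of 2 only slow the reaction.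

Step 2
Reactants: 3 1,1-di-tert-butyl 3-methyl 2-(2-methoxy-2-oxoethyl)propane-1,1,3-tricarboxylate
Product: 5 5-methoxy-3-(2-methoxy-2-oxoethyl)-5-oxopentanoic acid, via malonic acid 4 (not isolated)
Conditions: CF3CO2H, CH2Cl2, 25 °C; concentrate; toluene, 110 °C
Reagents that add atoms: none
Why: Acidolysis removes both tert-butyl esters while the methyl esters survive, and the malonic acid loses CO2 on heating. The product has one free acid (the future C4 carboxyl) and two methyl ester arms.

Step 3
Reactants: 5 5-methoxy-3-(2-methoxy-2-oxoethyl)-5-oxopentanoic acid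
Product: 7 4-(methoxycarbonyl)-3-[1-(methoxycarbonyl)propyl]hexanoic acid, via trilithium bis-enolate 6 (not isolated)
Conditions: LDA (3.3 equiv), THF, −78 °C; DMPU, EtI (2.6 equiv), −78 → −20 °C
Reagents that add atoms: iodoethane, CCI
Why: Ester enolate alkylation: at −78 °C the carboxylate protects its own α-CH2, so only the two methyl ester arms are enolised and each is ethylated once (the future C1 and C7 ethyl groups). The new centres are formed without control, which does not matter.

Step 4
Reactants: 7 4-(methoxycarbonyl)-3-[1-(methoxycarbonyl)propyl]hexanoic acid; 8 (4S)-4-benzyl-1,3-oxazolidin-2-one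
Product: 10 dimethyl 3-{2-[(4S)-4-benzyl-2-oxo-1,3-oxazolidin-3-yl]-2-oxoethyl}-2,4-diethylpentanedioate, via mixed pivalic anhydride 9 (not isolated)
Conditions: t-BuCOCl, Et3N, THF, −20 °C; then 8, LiCl, 25 °C
Reagents that add atoms: none
Why: N-Acylation of the oxazolidinone through the mixed anhydride, with attack at the less hindered carbonyl; the hindered methyl esters do not compete.

Step 5
Reactants: 10 dimethyl 3-{2-[(4S)-4-benzyl-2-oxo-1,3-oxazolidin-3-yl]-2-oxoethyl}-2,4-diethylpentanedioate
Product: 12 dimethyl 3-{(2S)-1-[(4S)-4-benzyl-2-oxo-1,3-oxazolidin-3-yl]-4-methoxy-1,4-dioxobutan-2-yl}-2,4-diethylpentanedioate, via sodium enolate 11 (not isolated)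
Conditions: NaN(SiMe3)2 (1.1 equiv), THF, −78 °C; BrCH2CO2Me (3 equiv), −78 → −45 °C
Reagents that add atoms: methyl bromoacetate, COC(=O)CBr
Why: Evans alkylation: only the imide α-CH2 is acidic enough for the silylamide, and the chelated (Z)-enolate is alkylated on the face away from the benzyl group. This sets C3a as (S) and introduces the C3 arm.

Step 6
Reactants: 12 dimethyl 3-{(2S)-1-[(4S)-4-benzyl-2-oxo-1,3-oxazolidin-3-yl]-4-methoxy-1,4-dioxobutan-2-yl}-2,4-diethylpentanedioate
Product: 13 dimethyl 2,4-diethyl-3-[(2S)-1-(ethylsulfanyl)-4-methoxy-1,4-dioxobutan-2-yl]pentanedioate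
Conditions: EtSH, n-BuLi, THF, 0 °C
Reagents that add atoms: ethanethiol, CCS
Why: Lithium thiolate cleaves the exocyclic imide carbonyl much faster than the methyl esters and does not epimerise the α-centre. The auxiliary is recovered and C4 is left as a thioester for a neutral ketone synthesis.

Step 7
Reactants: 14 (2E)-3-phenylprop-2-enal
Product: 15 [(1E)-4,4-dibromobuta-1,3-dien-1-yl]benzene
Conditions: CBr4 (2 equiv), PPh3 (4 equiv), CH2Cl2, 0 °C
Reagents that add atoms: carbon tetrabromide, BrC(Br)(Br)Br
Why: First stage of the Corey–Fuchs sequence: Wittig dibromomethylenation of the aldehyde, leaving the styryl alkene untouched.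

Step 8
Reactants: 15 [(1E)-4,4-dibromobuta-1,3-dien-1-yl]benzene
Product: 17 [(1E)-but-1-en-3-yn-1-yl]benzene, via lithium acetylide 16 (not isolated)
Conditions: n-BuLi (2.1 equiv), THF, −78 → 0 °C; H2O
Reagents that add atoms: none
Why: Second stage of the Corey–Fuchs sequence: bromine–lithium exchange, rearrangement of the carbenoid to the alkyne and deprotonation give the acetylide, which is protonated on work-up.

Step 9
Reactants: 17 [(1E)-but-1-en-3-yn-1-yl]benzene
Product: 19 [(1E,3E)-3-ethyl-4-iodobuta-1,3-dien-1-yl]benzene, via dienylcopper 18 (not isolated)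
Conditions: EtMgBr, CuBr·SMe2, Et2O–Me2S, −45 °C; 17, −45 → −25 °C; then I2, THF, −78 → 0 °C
Reagents that add atoms: ethylmagnesium bromide, CC[Mg]Br; iodine, II
Why: Normant carbocupration: ethylcopper adds syn across the terminal alkyne, with ethyl on the internal carbon and copper on the terminus. Iodinolysis with retention gives the iodide cis to ethyl, which is the (E)-geometry later needed at C5=C6.

Step 10
Reactants: 19 [(1E,3E)-3-ethyl-4-iodobuta-1,3-dien-1-yl]benzene; 13 dimethyl 2,4-diethyl-3-[(2S)-1-(ethylsulfanyl)-4-methoxy-1,4-dioxobutan-2-yl]pentanedioate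
Product: 22 dimethyl 2,4-diethyl-3-[(3S,5E,7E)-6-ethyl-1-methoxy-1,4-dioxo-8-phenylocta-5,7-dien-3-yl]pentanedioate, via dienyllithium 20 (not isolated), via dienylzinc chloride 21 (not isolated)
Conditions: 19, t-BuLi (2.1 equiv), Et2O, −78 °C; ZnCl2, THF, −78 → 0 °C; then 13, PdCl2(PPh3)2 (5 mol %), THF–toluene, 25 °C
Reagents that add atoms: none
Why: Fukuyama coupling: the alkenylzinc, made with retention of geometry, acylates at the thioester under palladium catalysis. The conditions are neutral, so the three methyl esters and the C3a stereocentre are untouched and the C4–C5 bond is formed without over-addition.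

Step 11
Reactants: 22 dimethyl 2,4-diethyl-3-[(3S,5E,7E)-6-ethyl-1-methoxy-1,4-dioxo-8-phenylocta-5,7-dien-3-yl]pentanedioate
Product: 24 dimethyl 2,4-diethyl-3-{(2S,3S)-2-[(1E,3E)-2-ethyl-4-phenylbuta-1,3-dien-1-yl]-2-methyl-5-oxooxolan-3-yl}pentanedioate, via cerium alkoxide 23 (not isolated)
Conditions: MeLi (1.3 equiv), CeCl3 (1.4 equiv), THF, −78 °C; then 25 °C
Reagents that add atoms: methyllithium, [Li]C
Why: The organocerium reagent adds 1,2 to the dienone without enolisation or ester attack. Under Felkin–Anh control methyl enters anti to the branched C7a chain on C3a, with the CH2CO2Me group beside the carbonyl oxygen, which gives the (S)-carbinol at C4. On warming the tertiary alkoxide closes the five-membered lactone on the unbranched C3 ester (5-exo-trig), about a hundred times faster than a six-membered closure.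

Step 12
Reactants: 24 dimethyl 2,4-diethyl-3-{(2S,3S)-2-[(1E,3E)-2-ethyl-4-phenylbuta-1,3-dien-1-yl]-2-methyl-5-oxooxolan-3-yl}pentanedioate
Product: 27 methyl 2-[(2S,3S,4R)-5-ethyl-2-[(1E,3E)-2-ethyl-4-phenylbuta-1,3-dien-1-yl]-4-(1-methoxy-1-oxobutan-2-yl)-2-methyl-6-oxooxan-3-yl]acetate, via potassium hydroxy carboxylate 25 (not isolated), via potassium lactone carboxylate 26 (not isolated)
Conditions: KOH (1.05 equiv), THF–H2O, 0 °C; evaporate, toluene azeotrope; KOtBu (0.2 equiv), 18-crown-6, THF, 25 °C; MeI, DMF, 0 → 25 °C
Reagents that add atoms: potassium hydroxide, [K+].[OH-]; iodomethane, CI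
Why: Hydroxide opens the unhindered lactone carbonyl in preference to the hindered arm esters. With the C3 carboxyl masked as its salt, the tertiary alkoxide can only close the six-membered lactone on a butanoate arm, and the carboxylate is then O-methylated under acid-free conditions. Closure is reversible through methoxide and should favour the chair with the dienyl group and both chains equatorial and only methyl axial, which places the C7a chain trans to the C3a chain (4R); C7a-epimeric lactones, if formed, are removed at this stage.

Step 13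
Reactants: 27 methyl 2-[(2S,3S,4R)-5-ethyl-2-[(1E,3E)-2-ethyl-4-phenylbuta-1,3-dien-1-yl]-4-(1-methoxy-1-oxobutan-2-yl)-2-methyl-6-oxooxan-3-yl]acetate
Product: 30 (1R,2S,5S,6R)-1,2-diethyl-6-(1-methoxy-1-oxobutan-2-yl)-5-(2-methoxy-2-oxoethyl)-4-methyl-2-[(E)-2-phenylethenyl]cyclohex-3-ene-1-carboxylic acid, via silyl ketene acetal 28 (not isolated), via trimethylsilyl ester 29 (not isolated)
Conditions: LDA (4 equiv), Me3SiCl–Et3N (1:1, premixed), THF, −78 °C; then 25 → 65 °C; 1 M HCl
Reagents that add atoms: none
Why: Ireland–Claisen rearrangement run as a lactone ring contraction: amide base in the presence of Me3SiCl (internal quench) converts the lactone and both ester groups into silyl ketene acetals before any enolate can condense, and only the lactone acetal 28 holds an allylic C–O bond (C7=C8–O–C4–C5=C6). On warming it undergoes a concerted suprafacial [3,3] shift in which C6–C7 forms as C4–O breaks; the closest known reaction type is the silyl ketene acetal rearrangement of 6-alkenyl δ-lactones to cyclohex-3-enecarboxylic acids. Ring B (C3a–C4–C5–C6–C7–C7a) is closed sigmatropically through a boat, 2-oxabicyclo[2.2.2]octene-like transition state, because the two-carbon tether C3a–C7a joins the termini C4 and C7 and excludes the chair. C7: the dienyl arm can reach the ketene acetal only on the lactone face to which it is attached at C4, which is also the face of the C7a side chain, so the ethyl group ends cis and the new carboxyl group trans to that chain; the controlling element is the C4 configuration from step 11. C6: the (E)-C5=C6 geometry puts the C6 ethyl group under the C7–C7a bond and the styryl group under the C7 ethyl group in the boat, so the two ethyl groups end cis. The step needs chemoselectivity (only 28 can rearrange), reaction at the proximal C5=C6 bond (the only one in a 1,5-relationship to C7) and complete silylation of the hindered C7–H, which the excess base and the in situ trap should secure; the temperature is kept low so that heterolysis of the tertiary dienylic C4–O bond does not compete. Acidic work-up returns the two methyl esters and frees the C7 acid from its silyl ester 29.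

Step 14
Reactants: 30 (1R,2S,5S,6R)-1,2-diethyl-6-(1-methoxy-1-oxobutan-2-yl)-5-(2-methoxy-2-oxoethyl)-4-methyl-2-[(E)-2-phenylethenyl]cyclohex-3-ene-1-carboxylic acid
Product: 32 (3aS,6S,7R,7aR)-1,6,7-triethyl-3-(methoxycarbonyl)-3,4-dimethyl-2-oxo-6-[(E)-2-phenylethenyl]-2,3,3a,6,7,7a-hexahydro-1H-indene-7-carboxylic acid, via dilithium keto ester enolate 31 (not isolated)
Conditions: LiN(SiMe3)2 (3.5 equiv), THF, −78 → 0 °C; then MeI (1.5 equiv), DMPU, 0 → 25 °C; dilute HCl
Reagents that add atoms: iodomethane, CI
Why: Dieckmann condensation then C-alkylation in one flask: the accessible C3 methylene ester is enolised and attacks the C1 ester carbonyl (5-exo-trig) across the trans-diequatorial arms, and only this mode gives a product that is drained as a stabilised β-keto ester enolate. The C7 acid is present as its lithium carboxylate, which is neither electrophilic nor methylated in THF, and methyl iodide then alkylates C3.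

Step 15
Reactants: 32 (3aS,6S,7R,7aR)-1,6,7-triethyl-3-(methoxycarbonyl)-3,4-dimethyl-2-oxo-6-[(E)-2-phenylethenyl]-2,3,3a,6,7,7a-hexahydro-1H-indene-7-carboxylic acid
Product: 34 (1S,3S,3aR,6S,7R,7aR)-1,6,7-triethyl-3,4-dimethyl-2-oxo-6-[(E)-2-phenylethenyl]-2,3,3a,6,7,7a-hexahydro-1H-indene-7-carboxylic acid, via ketone epimer mixture 33 (not isolated)
Conditions: LiCl, H2O, DMSO, 150 °C; then DBU, 60 °C; dilute HCl
Reagents that add atoms: none
Why: Krapcho dealkoxycarbonylation (chloride demethylates the activated ester, then CO2 is lost) under near-neutral conditions that spare the alkenes and the acid. Base then equilibrates C1 and C3 to the isomer in which ethyl is trans to C7 and methyl is trans to C4, the most stable arrangement on the trans-fused cyclopentanone, which is the target.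

## Compound list

1 | di-tert-butyl propanedioate | CC(C)(C)OC(=O)CC(=O)OC(C)(C)C | starting material
2 | dimethyl (2E)-pent-2-enedioate | COC(=O)/C=C/CC(=O)OC | starting material
3 | 1,1-di-tert-butyl 3-methyl 2-(2-methoxy-2-oxoethyl)propane-1,1,3-tricarboxylate | COC(=O)CC(CC(=O)OC)C(C(=O)OC(C)(C)C)C(=O)OC(C)(C)C | intermediate
4 | 2-(1,5-dimethoxy-1,5-dioxopentan-3-yl)propanedioic acid (not isolated) | COC(=O)CC(CC(=O)OC)C(C(=O)O)C(=O)O | intermediate
5 | 5-methoxy-3-(2-methoxy-2-oxoethyl)-5-oxopentanoic acid | COC(=O)CC(CC(=O)OC)CC(=O)O | intermediate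
6 | trilithium carboxylate bis(ester enolate) of 5 (not isolated) | [Li+].[Li+].[Li+].[O-]C(=O)CC(C=C([O-])OC)C=C([O-])OC | intermediate
7 | 4-(methoxycarbonyl)-3-[1-(methoxycarbonyl)propyl]hexanoic acid (stereoisomer mixture in the two arms) | CCC(C(=O)OC)C(CC(=O)O)C(CC)C(=O)OC | intermediate
8 | (4S)-4-benzyl-1,3-oxazolidin-2-one | O=C1OC[C@H](Cc2ccccc2)N1 | starting material
9 | mixed anhydride of 7 with 2,2-dimethylpropanoic acid (not isolated) | CCC(C(=O)OC)C(CC(=O)OC(=O)C(C)(C)C)C(CC)C(=O)OC | intermediate
10 | dimethyl 3-{2-[(4S)-4-benzyl-2-oxo-1,3-oxazolidin-3-yl]-2-oxoethyl}-2,4-diethylpentanedioate (arm epimers) | O=C1OC[C@H](Cc2ccccc2)N1C(=O)CC(C(CC)C(=O)OC)C(CC)C(=O)OC | intermediate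
11 | sodium (Z)-enolate of 10 (not isolated) | O=C1OC[C@H](Cc2ccccc2)N1/C([O-])=C/C(C(CC)C(=O)OC)C(CC)C(=O)OC.[Na+] | intermediate
12 | dimethyl 3-{(2S)-1-[(4S)-4-benzyl-2-oxo-1,3-oxazolidin-3-yl]-4-methoxy-1,4-dioxobutan-2-yl}-2,4-diethylpentanedioate (arm epimers) | O=C1OC[C@H](Cc2ccccc2)N1C(=O)[C@@H](CC(=O)OC)C(C(CC)C(=O)OC)C(CC)C(=O)OC | intermediate
13 | dimethyl 2,4-diethyl-3-[(2S)-1-(ethylsulfanyl)-4-methoxy-1,4-dioxobutan-2-yl]pentanedioate (arm epimers) | CCSC(=O)[C@@H](CC(=O)OC)C(C(CC)C(=O)OC)C(CC)C(=O)OC | intermediate
14 | (2E)-3-phenylprop-2-enal | O=C/C=C/c1ccccc1 | starting material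
15 | [(1E)-4,4-dibromobuta-1,3-dien-1-yl]benzene | BrC(Br)=C/C=C/c1ccccc1 | intermediate
16 | lithium (3E)-4-phenylbut-3-en-1-yn-1-ide (not isolated) | [Li]C#C/C=C/c1ccccc1 | intermediate
17 | [(1E)-but-1-en-3-yn-1-yl]benzene | C#C/C=C/c1ccccc1 | intermediate
18 | [(1E,3E)-2-ethyl-4-phenylbuta-1,3-dien-1-yl]copper (not isolated) | [Cu]/C=C(CC)/C=C/c1ccccc1 | intermediate
19 | [(1E,3E)-3-ethyl-4-iodobuta-1,3-dien-1-yl]benzene | I/C=C(CC)/C=C/c1ccccc1 | intermediate
20 | [(1E,3E)-2-ethyl-4-phenylbuta-1,3-dien-1-yl]lithium (not isolated) | [Li]/C=C(CC)/C=C/c1ccccc1 | intermediate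
21 | chloro[(1E,3E)-2-ethyl-4-phenylbuta-1,3-dien-1-yl]zinc (not isolated) | Cl[Zn]/C=C(CC)/C=C/c1ccccc1 | intermediate
22 | dimethyl 2,4-diethyl-3-[(3S,5E,7E)-6-ethyl-1-methoxy-1,4-dioxo-8-phenylocta-5,7-dien-3-yl]pentanedioate (arm epimers) | COC(=O)C[C@@H](C(C(CC)C(=O)OC)C(CC)C(=O)OC)C(=O)/C=C(CC)/C=C/c1ccccc1 | intermediate
23 | dichlorocerium (3S,4S)-alkoxide from methyl addition to 22 (not isolated) | COC(=O)C[C@@H](C(C(CC)C(=O)OC)C(CC)C(=O)OC)[C@](C)(O[Ce](Cl)Cl)/C=C(CC)/C=C/c1ccccc1 | intermediate
24 | dimethyl 2,4-diethyl-3-{(2S,3S)-2-[(1E,3E)-2-ethyl-4-phenylbuta-1,3-dien-1-yl]-2-methyl-5-oxooxolan-3-yl}pentanedioate (arm epimers) | COC(=O)C(CC)C(C(CC)C(=O)OC)[C@@H]1CC(=O)O[C@]1(C)/C=C(CC)/C=C/c1ccccc1 | intermediate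
25 | potassium salt of the hydroxy acid from opening of the lactone of 24 (not isolated) | COC(=O)C(CC)C(C(CC)C(=O)OC)[C@H](CC(=O)[O-])[C@](C)(O)/C=C(CC)/C=C/c1ccccc1.[K+] | intermediate
26 | potassium 2-[(2S,3S,4R)-5-ethyl-2-[(1E,3E)-2-ethyl-4-phenylbuta-1,3-dien-1-yl]-4-(1-methoxy-1-oxobutan-2-yl)-2-methyl-6-oxooxan-3-yl]acetate (not isolated) | CCC1C(=O)O[C@](C)(/C=C(CC)/C=C/c2ccccc2)[C@@H](CC(=O)[O-])[C@@H]1C(CC)C(=O)OC.[K+] | intermediate
27 | methyl 2-[(2S,3S,4R)-5-ethyl-2-[(1E,3E)-2-ethyl-4-phenylbuta-1,3-dien-1-yl]-4-(1-methoxy-1-oxobutan-2-yl)-2-methyl-6-oxooxan-3-yl]acetate (epimers at ring C5 and at the butan-2-yl carbon) | CCC1C(=O)O[C@](C)(/C=C(CC)/C=C/c2ccccc2)[C@@H](CC(=O)OC)[C@@H]1C(CC)C(=O)OC | intermediate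
28 | trimethylsilyl ketene acetal of the lactone of 27, drawn with only the lactone silylated (not isolated) | CCC1=C(O[Si](C)(C)C)O[C@](C)(/C=C(CC)/C=C/c2ccccc2)[C@@H](CC(=O)OC)[C@@H]1C(CC)C(=O)OC | intermediate
29 | trimethylsilyl ester of 30 (not isolated) | COC(=O)C[C@@H]1C(C)=C[C@@](/C=C/c2ccccc2)(CC)[C@](CC)(C(=O)O[Si](C)(C)C)[C@H]1C(CC)C(=O)OC | intermediate
30 | (1R,2S,5S,6R)-1,2-diethyl-6-(1-methoxy-1-oxobutan-2-yl)-5-(2-methoxy-2-oxoethyl)-4-methyl-2-[(E)-2-phenylethenyl]cyclohex-3-ene-1-carboxylic acid (epimers at the butan-2-yl carbon) | COC(=O)C[C@@H]1C(C)=C[C@@](/C=C/c2ccccc2)(CC)[C@](CC)(C(=O)O)[C@H]1C(CC)C(=O)OC | intermediate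
31 | dilithium salt (C7 carboxylate and C2/C3 enolate) of the Dieckmann product (not isolated) | CCC1C([O-])=C(C(=O)OC)[C@@H]2C(C)=C[C@@](/C=C/c3ccccc3)(CC)[C@](CC)(C(=O)[O-])[C@H]21.[Li+].[Li+] | intermediate
32 | (3aS,6S,7R,7aR)-1,6,7-triethyl-3-(methoxycarbonyl)-3,4-dimethyl-2-oxo-6-[(E)-2-phenylethenyl]-2,3,3a,6,7,7a-hexahydro-1H-indene-7-carboxylic acid (epimers at C1 and C3) | CCC1C(=O)C(C)(C(=O)OC)[C@@H]2C(C)=C[C@@](/C=C/c3ccccc3)(CC)[C@](CC)(C(=O)O)[C@H]21 | intermediate
33 | (3aR,6S,7R,7aR)-1,6,7-triethyl-3,4-dimethyl-2-oxo-6-[(E)-2-phenylethenyl]-2,3,3a,6,7,7a-hexahydro-1H-indene-7-carboxylic acid, C1/C3 epimer mixture (not isolated) | CCC1C(=O)C(C)[C@@H]2C(C)=C[C@@](/C=C/c3ccccc3)(CC)[C@](CC)(C(=O)O)[C@H]21 | intermediate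
34 | (1S,3S,3aR,6S,7R,7aR)-1,6,7-triethyl-3,4-dimethyl-2-oxo-6-[(E)-2-phenylethenyl]-2,3,3a,6,7,7a-hexahydro-1H-indene-7-carboxylic acid | CC[C@@H]1C(=O)[C@@H](C)[C@@H]2C(C)=C[C@@](/C=C/c3ccccc3)(CC)[C@](CC)(C(=O)O)[C@H]21 | target

## Step count and least certain steps

Total step count: 15. Longest linear sequence: 12 (steps 1–6 and 10–15); steps 7–9 make the dienyl iodide that joins at step 10.

**Step 13 (key step).** The most likely failure is incomplete silylation of the hindered C7–H, so that the faster-formed enolate of the unbranched C3 ester condenses with the lactone carbonyl. Heterolysis of the tertiary dienylic C4–O bond (elimination) could also win over a boat that is sterically loaded, because the C1 chain and the C6 ethyl group are brought together. The fallback sets out from 26, the potassium carboxylate formed in step 12 before methylation, in which the C3 arm cannot be enolised. KN(SiMe3)2 (2.5 equiv) in toluene–THF from −78 to 25 °C should form the lactone enolate, whose anion-accelerated ester-enolate Claisen rearrangement runs below the temperature at which ionisation matters. Acidification should give the diacid (1R,2S,5S,6R)-5-(carboxymethyl)-1,2-diethyl-6-(1-methoxy-1-oxobutan-2-yl)-4-methyl-2-[(E)-2-phenylethenyl]cyclohex-3-ene-1-carboxylic acid F1. Fischer esterification (MeOH, catalytic HCl, 25 °C) then esterifies only the unhindered acetic acid group and comes back to the route at 30.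

**Step 12.** The most likely failure is ring closure on the other diastereotopic butanoate arm, which loses control at C7a: the chair with the dienyl group equatorial may be only slightly better than the chair with it axial, so the equilibrium could be poorly biased. The fallback moves the C7a decision from a ring closure to a C–C bond formation. It sets out from 8 and commercial 5-methoxy-5-oxopentanoic acid (COC(=O)CCCC(=O)O).
- The conditions of step 4 should give methyl 5-[(4S)-4-benzyl-2-oxo-1,3-oxazolidin-3-yl]-5-oxopentanoate F2.
- Alkylation as in step 5 should give dimethyl (3R)-3-{[(4S)-4-benzyl-2-oxo-1,3-oxazolidin-3-yl]carbonyl}hexanedioate F3.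
- Thiolysis as in step 6 should give dimethyl (3R)-3-[(ethylsulfanyl)carbonyl]hexanedioate F4.
- Coupling with 21 as in step 10 should give dimethyl (3R)-3-[(2E,4E)-3-ethyl-5-phenylpenta-2,4-dienoyl]hexanedioate F5.
- Methyl addition and warming should give methyl 3-{(2S,3R)-2-[(1E,3E)-2-ethyl-4-phenylbuta-1,3-dien-1-yl]-2-methyl-5-oxooxolan-3-yl}propanoate F6. Here both C3a chains are primary, so the substrate offers little facial bias; the addition would be run under the catalyst-controlled conditions named for step 11, and the C4 epimers separated at this stage if necessary.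
- The conditions of step 12, now with a single arm and no choice, should give methyl 2-{(2S,3R)-2-[(1E,3E)-2-ethyl-4-phenylbuta-1,3-dien-1-yl]-2-methyl-6-oxooxan-3-yl}acetate F7.
- LDA and PhSeBr at −78 °C, then NaIO4, should give methyl 2-{(2S,3S)-2-[(1E,3E)-2-ethyl-4-phenylbuta-1,3-dien-1-yl]-2-methyl-6-oxo-3,6-dihydro-2H-pyran-3-yl}acetate F8.
- The lithium enolate of methyl butanoate should add to C7a anti to the C3a chain, and trapping of the lactone enolate with ethyl triflate at −78 °C comes back to the route at 27.

This costs the Felkin bias of step 11, so it is held in reserve.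

**Step 11.** The most likely failure is poor facial selectivity in the methyl addition, because the preference rests only on the size difference between the two C3a chains; some conjugate addition is also possible. The fallback replaces substrate control by catalyst control. It sets out from 22 and uses Me2Zn and Ti(OiPr)4 with a chiral trans-cyclohexane-1,2-diyl bis(hydroxycamphorsulfonamide) ligand, a known enantioselective methyl addition to α,β-unsaturated ketones, with the ligand enantiomer chosen to match the Felkin sense. After warming it comes back to the route at 24 and makes no new compound.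

**Step 9.** The most likely failure is carbometalation with the wrong regiochemistry, or conjugate addition across the enyne to an allenyl species, with erosion of the C5=C6 geometry. The fallback sets out from 17. Syn bromoboration (BBr3, CH2Cl2, −78 °C; then pinacol) should give 2-[(1Z,3E)-2-bromo-4-phenylbuta-1,3-dien-1-yl]-4,4,5,5-tetramethyl-1,3,2-dioxaborolane F9. Negishi coupling with Et2Zn (Pd(PtBu3)2 cat., THF) replaces bromine by ethyl with retention and should give 2-[(1E,3E)-2-ethyl-4-phenylbuta-1,3-dien-1-yl]-4,4,5,5-tetramethyl-1,3,2-dioxaborolane F10. Iododeboronation with retention (I2, NaOH) comes back to the route at 19.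

Further compounds
F1 | step 13 | (1R,2S,5S,6R)-5-(carboxymethyl)-1,2-diethyl-6-(1-methoxy-1-oxobutan-2-yl)-4-methyl-2-[(E)-2-phenylethenyl]cyclohex-3-ene-1-carboxylic acid | OC(=O)C[C@@H]1C(C)=C[C@@](/C=C/c2ccccc2)(CC)[C@](CC)(C(=O)O)[C@H]1C(CC)C(=O)OC
F2 | step 12 | methyl 5-[(4S)-4-benzyl-2-oxo-1,3-oxazolidin-3-yl]-5-oxopentanoate | O=C1OC[C@H](Cc2ccccc2)N1C(=O)CCCC(=O)OC
F3 | step 12 | dimethyl (3R)-3-{[(4S)-4-benzyl-2-oxo-1,3-oxazolidin-3-yl]carbonyl}hexanedioate | O=C1OC[C@H](Cc2ccccc2)N1C(=O)[C@@H](CC(=O)OC)CCC(=O)OC
F4 | step 12 | dimethyl (3R)-3-[(ethylsulfanyl)carbonyl]hexanedioate | CCSC(=O)[C@@H](CC(=O)OC)CCC(=O)OC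
F5 | step 12 | dimethyl (3R)-3-[(2E,4E)-3-ethyl-5-phenylpenta-2,4-dienoyl]hexanedioate | COC(=O)C[C@@H](CCC(=O)OC)C(=O)/C=C(CC)/C=C/c1ccccc1
F6 | step 12 | methyl 3-{(2S,3R)-2-[(1E,3E)-2-ethyl-4-phenylbuta-1,3-dien-1-yl]-2-methyl-5-oxooxolan-3-yl}propanoate | COC(=O)CC[C@@H]1CC(=O)O[C@]1(C)/C=C(CC)/C=C/c1ccccc1
F7 | step 12 | methyl 2-{(2S,3R)-2-[(1E,3E)-2-ethyl-4-phenylbuta-1,3-dien-1-yl]-2-methyl-6-oxooxan-3-yl}acetate | COC(=O)C[C@H]1CCC(=O)O[C@]1(C)/C=C(CC)/C=C/c1ccccc1
F8 | step 12 | methyl 2-{(2S,3S)-2-[(1E,3E)-2-ethyl-4-phenylbuta-1,3-dien-1-yl]-2-methyl-6-oxo-3,6-dihydro-2H-pyran-3-yl}acetate | COC(=O)C[C@H]1C=CC(=O)O[C@]1(C)/C=C(CC)/C=C/c1ccccc1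
F0 | step 11 | none | none
F9 | step 9 | 2-[(1Z,3E)-2-bromo-4-phenylbuta-1,3-dien-1-yl]-4,4,5,5-tetramethyl-1,3,2-dioxaborolane | CC1(C)OB(/C=C(Br)/C=C/c2ccccc2)OC1(C)C
F10 | step 9 | 2-[(1E,3E)-2-ethyl-4-phenylbuta-1,3-dien-1-yl]-4,4,5,5-tetramethyl-1,3,2-dioxaborolane | CC1(C)OB(/C=C(CC)/C=C/c2ccccc2)OC1(C)C
A1 | alternative 1 | 3,4-diethyl-6-methyl-2H-pyran-2-one | CCc1cc(C)oc(=O)c1CC
A2 | alternative 1 | dimethyl (2E)-but-2-enedioate | COC(=O)/C=C/C(=O)OC
A3 | alternative 1 | dimethyl 4,5-diethyl-1-methyl-3-oxo-2-oxabicyclo[2.2.2]oct-5-ene-7,8-dicarboxylate | CCC1=C[C@@]2(C)OC(=O)[C@]1(CC)[C@@H](C(=O)OC)[C@@H]2C(=O)OC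
A4 | alternative 2 | methyl (4Z,6E)-2-(but-1-yn-1-yl)-3-ethenyl-2,3-diethyl-5-methylocta-4,6-dienoate | CCC#C[C@@](CC)(C(=O)OC)[C@@](CC)(C=C)/C=C(C)\C=C\C
A5 | alternative 2 | methyl 6-ethenyl-1,6,7-triethyl-3,4-dimethyl-2-oxo-3,3a,6,7-tetrahydro-2H-indene-7-carboxylate | CCC1=C2[C@H]([C@H](C)C1=O)C(C)=C[C@@](C=C)(CC)[C@]2(CC)C(=O)OC
A6 | alternative 3 | methyl 3-ethenyl-2,3-diethyl-2-[2-ethyl-4-methyl-3-oxo-5-(prop-1-en-2-yl)cyclopentyl]pent-4-enoate | CC[C@@H]1C(=O)[C@@H](C)[C@H](C(C)=C)[C@H]1[C@@](CC)(C(=O)OC)C(CC)(C=C)C=C
A7 | alternative 3 | methyl (1S,3S,3aR,6S,7R,7aR)-6-ethenyl-1,6,7-triethyl-3,4-dimethyl-2-oxo-2,3,3a,6,7,7a-hexahydro-1H-indene-7-carboxylate | CC[C@@H]1C(=O)[C@@H](C)[C@@H]2C(C)=C[C@@](C=C)(CC)[C@](CC)(C(=O)OC)[C@H]21
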